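**Retrosynthetic overview**
1. Ferugin comes from triol silyl ether 15 by Mitsunobu aroylation at C-c with inversion, then desilylation. SmI2 cleavage of an α-alkoxy ketone in the oxa-bridged tricycle 12 gives the trans ring-fusion H and the free allylic OH.
2. Tricycle 10 comes from an intramolecular 3-oxidopyrylium/alkene [5+2] cycloaddition of acetoxypyranone 9. This single step closes the cyclopentanone (tether) and the seven-membered ring, and sets the quaternary C–Me centre and the C–O bridge. Both rings form here.
3. Pyranone 9 comes from Achmatowicz ring expansion (dearomatization) of furyl α-ketol 7. The α-ketol is built from 3-methylfuran by C-5 borylation, glyoxylate addition, Weinreb amide formation and Grignard addition.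
4. The iPr/tertiary alcohol (organocerium addition) and the exocyclic methylene (deconjugation of a β-methyl enone) are installed at the bridged stage. There, the quaternary bridgehead and the anti-Bredt bridgehead C–H block competing enolisations.

Assumption: 4-(TBSO)benzoic acid (16) is bought (or made from 4-hydroxybenzoic acid and TBSCl). Organometallic reagents are used as commercial or freshly prepared solutions.

**Step 1**
Reactants: 1 (3-methylfuran)
Product: 2 (2-(4-methylfuran-2-yl)-4,4,5,5-tetramethyl-1,3,2-dioxaborolane)
Conditions: B2pin2, [Ir(OMe)(cod)]2 (1.5 mol %), dtbpy (3 mol %), THF, 80 °C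
Reagents that add atoms: bis(pinacolato)diboron, CC1(C)OB(OC1(C)C)B1OC(C)(C)C(C)(C)O1 (adds Bpin)
Why: Ir-catalysed C–H borylation is sterically controlled, so it occurs at the α-CH remote from the 3-methyl group (C-5). No stereocentre is formed.

**Step 2**
Reactants: 2, 3 (ethyl glyoxylate)
Product: 4 (ethyl 2-hydroxy-2-(4-methylfuran-2-yl)acetate, racemic)
Conditions: [Rh(cod)OH]2 (2.5 mol %), dppb (6 mol %), dioxane/H2O 10:1, 60 °C
Reagents that add atoms: none (water supplies only the proton)
Why: Proposed new method: Rh–OH transmetalation of the furyl-Bpin, 1,2-insertion into the glyoxylate C=O and protonolysis; the closest known reaction is the Miyaura–Hayashi Rh-catalysed addition of aryl-boron reagents to glyoxylates. The new carbinol stereocentre is later destroyed in the oxidopyrylium, so racemic 4 is acceptable.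

**Step 3**
Reactants: 4
Product: 5 (2-hydroxy-N-methoxy-N-methyl-2-(4-methylfuran-2-yl)acetamide)
Conditions: MeONHMe·HCl, iPrMgCl (4 equiv), THF, –20 → 0 °C
Reagents that add atoms: N,O-dimethylhydroxylamine hydrochloride, CONC.Cl (adds N(OMe)Me)
Why: Grignard-mediated aminolysis of the ester (Williams Weinreb amide formation); no new stereocentre.

**Step 4**
Reactants: 5, 6 (4-bromo-2-methylbut-1-ene, converted to its Grignard reagent)
Product: 7 (1-hydroxy-5-methyl-1-(4-methylfuran-2-yl)hex-5-en-2-one, racemic)
Conditions: (3-methylbut-3-enyl)MgBr (3 equiv, from 6 and Mg), THF, –78 → 0 °C; aq NH4Cl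
Reagents that add atoms: (3-methylbut-3-en-1-yl)magnesium bromide, C=C(C)CC[Mg]Br (adds C5H9)
Why: The Weinreb ketone synthesis stops cleanly at the chelated tetrahedral intermediate and gives the α-ketol; the carbinol centre is destroyed in step 7.

**Step 5**
Reactants: 7
Product: 8 (6-hydroxy-5-methyl-2-(4-methylpent-4-enoyl)-2H-pyran-3(6H)-one, anomer/epimer mixture)
Conditions: NBS (1.05 equiv), NaHCO3, NaOAc·3H2O, THF/H2O 4:1, –10 → 0 °C
Reagents that add atoms: water, O (supplies the C-6 hydroxyl oxygen)
Why: Achmatowicz oxidative ring expansion dearomatizes the furan to the pyranone; the furan reacts much faster than the remote 1,1-disubstituted alkene. The 4-methyl group ends up at C-5 of the pyranone, and the ring stereocentres are erased in step 7.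

**Step 6**
Reactants: 8
Product: 9 (6-acetoxy-5-methyl-2-(4-methylpent-4-enoyl)-2H-pyran-3(6H)-one)
Conditions: Ac2O (1.5 equiv), pyridine, DMAP (5 mol %), CH2Cl2, 0 °C
Reagents that add atoms: acetic anhydride, CC(=O)OC(C)=O (adds Ac)
Why: Acetylation of the hemiacetal creates the leaving group needed to generate the oxidopyrylium; no stereocentre is retained.

**Step 7**
Reactants: 9
Product: 10 (oxa-bridged tricycle, CC1=CC(=O)[C@@]32[C@](C)(CCC2=O)C[C@@H]1O3)
Conditions: chiral aminothiourea catalyst (20 mol %), iPr2NEt (1.2 equiv), MTBE, 40 → 60 °C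
Reagents that add atoms: none (AcOH is lost)
Why: Proposed new method: the base forms the acidic C-2 enolate and eliminates AcO⁻, giving the 2-acyl-3-oxidopyrylium. A chiral H-bond-donor/amine ion pair then controls the face of the intramolecular [5+2] cycloaddition; the closest known reaction is the aminothiourea-catalysed intramolecular oxidopyrylium [5+2]. The three-atom tether closes the cyclopentanone and forces the tether carbon onto the exo position at C-7, so the quaternary methyl, the ring-fusion oxygen bridge and the CH–O bridgehead are fixed together; the bridge O and the exo ring bond are cis, which is the relative configuration of ferugin.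

**Step 8**
Reactants: 10
Product: 11 (tertiary alcohol, CC1=CC(=O)[C@@]32[C@](C)(CC[C@@]2(O)C(C)C)C[C@@H]1O3)
Conditions: iPrMgCl·LiCl, anhydrous CeCl3, THF, –78 °C
Reagents that add atoms: isopropylmagnesium chloride, CC(C)[Mg]Cl (adds iPr)
Why: Organocerium addition (Imamoto) goes to the more electrophilic saturated cyclopentanone rather than the β,β-disubstituted enone. It attacks the face anti to the angular methyl, setting the tertiary carbinol (OH cis to the methyl, iPr anti).

**Step 9**
Reactants: 11
Product: 12 (β,γ-enone with exocyclic methylene, C=C1CC(=O)[C@@]32[C@](C)(CC[C@@]2(O)C(C)C)C[C@@H]1O3)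
Conditions: LDA (3.5 equiv), THF, –78 °C, 1 h; then AcOH (6 equiv) in THF at –78 °C
Reagents that add atoms: none (H⁺ only)
Why: With the α′-position quaternary and the bridgehead γ′-H anti-Bredt, LDA can only remove a proton from the γ-methyl, giving a dienolate that is protonated kinetically at the α-carbon; this is deconjugative isomerisation and creates no stereocentre.

**Step 10**
Reactants: 12
Product: 13 (hydroxy ketone, C=C1CC(=O)[C@@H]2[C@](C)(CC[C@@]2(O)C(C)C)C[C@@H]1O)
Conditions: SmI2 (2.5 equiv), THF, MeOH (8 equiv), –78 → –20 °C
Reagents that add atoms: none (MeOH supplies H)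
Why: SmI2 cleaves the C–O bond α to the ketone (Molander), opening the oxygen bridge and leaving the free allylic alcohol at the other end. Protonation of the samarium enolate anti to the angular methyl sets the ring-fusion H trans to the methyl; this centre is α to the ketone and, if needed, is equilibrated under mild base.

**Step 11**
Reactants: 13
Product: 14 (C-j TBS ether, C=C1CC(=O)[C@@H]2[C@](C)(CC[C@@]2(O)C(C)C)C[C@@H]1O[Si](C)(C)C(C)(C)C)
Conditions: TBSCl (1.5 equiv), imidazole (3 equiv), DMF, 0 °C → rt
Reagents that add atoms: tert-butyldimethylsilyl chloride, CC(C)(C)[Si](C)(C)Cl (adds TBS)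
Why: The secondary allylic alcohol is silylated selectively over the hindered tertiary alcohol so that only C-c is acylated later; no stereocentre changes.

**Step 12**
Reactants: 14
Product: 15 (C-c epimeric alcohol, C=C1C[C@@H](O)[C@@H]2[C@](C)(CC[C@@]2(O)C(C)C)C[C@@H]1O[Si](C)(C)C(C)(C)C)
Conditions: NaBH4 (2 equiv), MeOH/CH2Cl2 1:1, –40 °C
Reagents that add atoms: none (hydride only)
Why: Borohydride attacks from the less hindered face, syn to the ring-fusion H and anti to the angular methyl and fused cyclopentane, giving the C-c alcohol opposite to that in ferugin. This is deliberate, to be corrected by inversion in step 13, and it also locks the ring-fusion H.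

**Step 13**
Reactants: 15, 16 (4-(tert-butyldimethylsilyloxy)benzoic acid)
Product: 17 (bis-TBS-protected ester)
Conditions: PPh3 (2 equiv), DIAD (2 equiv), toluene/THF, 0 °C → rt
Reagents that add atoms: 16, CC(C)(C)[Si](C)(C)Oc1ccc(cc1)C(=O)O (supplies the aroyl group)
Why: Mitsunobu esterification proceeds by SN2 with inversion at C-c, converting the epimeric alcohol into the ferugin configuration while installing the ester in one step.

**Step 14**
Reactants: 17
Product: 18 (ferugin)
Conditions: TBAF (4 equiv), AcOH (4 equiv), THF, 0 °C → rt
Reagents that add atoms: none (fluoride is removed with the silyl groups)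
Why: Buffered fluoride removes the secondary and aryl TBS ethers in one operation; no stereocentre is touched, giving ferugin.

**Compound list**

| No. | Name | SMILES | Role |
|---|---|---|---|
| 1 | 3-methylfuran | Cc1ccoc1 | starting material |
| 2 | 2-(4-methylfuran-2-yl)-pinacolboronate | Cc1cc(B2OC(C)(C)C(C)(C)O2)oc1 | intermediate |
| 3 | ethyl glyoxylate | CCOC(=O)C=O | starting material |
| 4 | ethyl 2-hydroxy-2-(4-methylfuran-2-yl)acetate (rac) | CCOC(=O)C(O)c1cc(C)co1 | intermediate |
| 5 | Weinreb α-hydroxy amide | CON(C)C(=O)C(O)c1cc(C)co1 | intermediate |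
| 6 | 4-bromo-2-methylbut-1-ene | C=C(C)CCBr | starting material |
| 7 | 1-hydroxy-5-methyl-1-(4-methylfuran-2-yl)hex-5-en-2-one | C=C(C)CCC(=O)C(O)c1cc(C)co1 | intermediate |
| 8 | 6-hydroxy-5-methyl-2-(4-methylpent-4-enoyl)-2H-pyran-3(6H)-one | CC(=C)CCC(=O)C1OC(O)C(C)=CC1=O | intermediate |
| 9 | 6-acetoxy analogue of 8 | CC(=O)OC1OC(C(=O)CCC(C)=C)C(=O)C=C1C | intermediate |
| 10 | oxa-bridged cyclopentanone-fused enone | CC1=CC(=O)[C@@]32[C@](C)(CCC2=O)C[C@@H]1O3 | intermediate |
| 11 | tertiary alcohol from iPr addition | CC1=CC(=O)[C@@]32[C@](C)(CC[C@@]2(O)C(C)C)C[C@@H]1O3 | intermediate |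
| 12 | exocyclic-methylene β,γ-enone | C=C1CC(=O)[C@@]32[C@](C)(CC[C@@]2(O)C(C)C)C[C@@H]1O3 | intermediate |
| 13 | hydroxy ketone (SmI2 product) | C=C1CC(=O)[C@@H]2[C@](C)(CC[C@@]2(O)C(C)C)C[C@@H]1O | intermediate |
| 14 | TBS ether of 13 | C=C1CC(=O)[C@@H]2[C@](C)(CC[C@@]2(O)C(C)C)C[C@@H]1O[Si](C)(C)C(C)(C)C | intermediate |
| 15 | C-c epimeric alcohol | C=C1C[C@@H](O)[C@@H]2[C@](C)(CC[C@@]2(O)C(C)C)C[C@@H]1O[Si](C)(C)C(C)(C)C | intermediate |
| 16 | 4-(TBSO)benzoic acid | CC(C)(C)[Si](C)(C)Oc1ccc(cc1)C(=O)O | starting material |
| 17 | bis-TBS ester | C=C1C[C@H](OC(=O)c2ccc(O[Si](C)(C)C(C)(C)C)cc2)[C@@H]2[C@](C)(CC[C@@]2(O)C(C)C)C[C@@H]1O[Si](C)(C)C(C)(C)C | intermediate |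
| 18 | ferugin | C=C1C[C@H](OC(=O)c2ccc(O)cc2)[C@@H]2[C@](C)(CC[C@@]2(O)C(C)C)C[C@@H]1O | target |

**Total step count:** 14. **Longest linear sequence:** 14 steps (1 → 2 → 4 → 5 → 7 → 8 → 9 → 10 → 11 → 12 → 13 → 14 → 15 → 17 → 18).

**Three steps most likely to fail**
1. **Step 7 (enantioselective [5+2]).** The catalyst may not control enantioselectivity for a 2-acyl dipole, or the tether may not give the exo product cleanly. Fallback: replace the ketone tether with an enantioenriched secondary h-OTBS tether made by Sharpless dihydroxylation of an E-alkene. That stereocentre controls the cycloaddition face by relay, is oxidized away to the ketone after cyclisation, and the route then continues from step 8.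
2. **Step 2 (Rh-catalysed addition of the furyl-Bpin to glyoxylate).** Heteroaryl boronates are prone to protodeboronation. Fallback: use 2-TMS-3-methylfuran, lithiate it at C-5, add to ethyl glyoxylate, and remove the silyl group after step 4.
3. **Step 13 (Mitsunobu on the hindered C-c alcohol).** Elimination may compete with inversion. Fallback: convert 15 to the triflate and displace with cesium 4-TBSO-benzoate (SN2). Alternatively, oxidize 15 back to the ketone and reduce it with a bulky hydride that attacks from the opposite face, giving the correct C-c epimer for direct acylation.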